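## The problem

The target is a diterpenoid with a trans-fused hydroazulene core: ring A (C1–C5) holds the C3=C4 alkene with a methyl on C4, and ring B (C1, C5–C10) holds the C6 alcohol, the C7 side chain and an exocyclic methylene on C10. The side chain is a 2,2,5-trisubstituted oxolane (C11–C14 and the ring oxygen) that ends in a tertiary acetate at C15. The four contiguous ring stereocentres can be relayed C1 → C7 → C6 → C5, whereas quaternary C11 and C14 lie beyond the C7–C11 bond and need their own absolute source, so C7 must be controlled by the ring and not by C11. With C6 as a ketone the trans fusion is fragile: C5 is α to the carbonyl and allylic, and C7 is α to the carbonyl and β to the oxolane oxygen, so base can epimerise C5, conjugate the alkene or open the heterocycle. The tertiary acetate excludes hard nucleophiles and long alkoxide treatment, the 1,1-disubstituted alkene is the first site attacked by osmium or ozone, and any leaving group on C5 is allylic. The enabling feature is the C6 oxygen next to the fusion carbon C5: a cis-fused six–six bicycle with C1 on a tertiary C6 carbinol and a leaving group on C5 cis to that hydroxyl gives the five–seven skeleton by a 1,2-shift of C1 from C6 to C5.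

## Retrosynthesis

**C6–H.** Target 24 is cut back to ketone 23. The forward step is a hydride reduction that must deliver hydrogen to the face opposite the C7 side chain under conditions too mild to enolise C5 or C7.

**C1–C5 (key cut).** Breaking C1–C5 in 23 and reconnecting C1 to C6 gives the cis-fused mesylate 22. This is preferred over closing the seven-membered ring directly because both rings become six-membered and the fusion stereochemistry becomes a stereospecific event. C10 already carries the methylene in 22, so nothing but the reduction follows the shift. The forward reaction needs the C5 oxygen cis to the C6 hydroxyl and on the α face (the face of H1).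

**The cis-5,6-diol.** Mesylate 22 comes from diol 21. Direct reduction of ketol 16 is rejected: the β face of its carbonyl is covered by the axial C1–C10 bond, so hydride should enter from the α face and give the useless trans-diol. Osmylation of a C5=C6 alkene is rejected because the exocyclic alkene and the ring-A alkene would compete. Oxygen is therefore always delivered from the open α face through two Wharton transpositions, 16 → 17 → 18 → 19 → 20 → 21. This costs five steps, which is the price of the carvone carbon map.

**C6–O.** Ketol 16 is cut to enone 15 by removing the C6 hydroxyl. C4 is sp2, so C6 is the only kinetic enolisation site, and the C7 substituent directs the oxidant to the α face.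

**C8–C9.** Enone 15 is traced to the nitro epoxy ketone 13, and 13 is opened at C8–C9 to allylic chloride 12 and hence to 11. A nitronate on C8 and a symmetric π-allyl unit on C9/C10 close a six-membered ring and leave the methylene in place. The nitro group and the epoxide mask are then removed in one radical step.

**C7–C8.** Cutting C7–C8 in 11 gives the (E)-alkylidene epoxy ketone 10 and nitromethane. An intramolecular delivery of C8 from the C1 side chain was rejected because it would attack the β face of C7 and give the C7 epimer. The intermolecular addition should take the α face, since allylic strain forces the C1 substituent axial on the β face. The epoxide mask keeps C3 from acting as a second acceptor.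

**C6=C7 and the building blocks.** Alkylidene 10 is cut to carvone oxide 7 and aldehyde 5. Oxide 7 comes in one step from (R)-carvone 6, which supplies C1–C6, the C4 methyl, C9, C10 and the methylene carbon. Aldehyde 5 comes from (R)-linalool 1 through cis-linalool oxide 3 and its acetate 4, which supply C7 and C11–C15 with both oxolane centres set. Nitromethane supplies C8.

## Roads not taken

Alternative 1: Cut C7–C8 in ring B. A sulfone carbanion at C8 opens a C7–C11 epoxide to give the ring-B sulfone A1. Merits: C7 and C11 are set together and stereospecifically by one epoxide, the C6 oxygen is already present, and there is no rearrangement. Weak points: a seven-membered ring must close by attack at an epoxide carbon next to a quaternary centre, a fully substituted trans cyclopentane (C1, C5, C6) is needed beforehand, and desulfonylation and oxolane closure remain. This road is better than the chosen plan in fixing C7 against C11 by reagent control and in avoiding the long diol sequence. The chosen plan sets against it six-membered ring closures and a fusion fixed by a stereospecific shift.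

Alternative 2: Contract carvone 6 before annulation. Photolysis of diazo ketone A2 in methanol forms C4–C5 by Wolff rearrangement and gives cyclopentene ester A3. Merits: ring A, C1, the ring alkene and the isopropenyl carbons arrive in very few steps from the same starting material, and here this road is clearly shorter. Weak points: A3 is a β,γ-unsaturated ester with an epimerisable C5, and the seven-membered ring, C6, C7 and the side chain are all still to be made with little help from the cyclopentene. The chosen plan sets against it that ring size and the C5 configuration are solved in one event.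

Alternative 3: Cut C1–C10 and C5–C6. Catalytic asymmetric conjugate addition of a silylvinyl copper reagent to cyclopentenone with aldol trapping gives A4. Merits: it is the most convergent road, the catalyst sets the absolute configuration, the trans C1/C5 relation is inherent and the C6 hydroxyl forms directly; in step count on paper it beats the chosen plan. Weak points: the aldehyde partner carries C7 α to the formyl group and β to the ring oxygen, so it can epimerise or eliminate; facial selectivity at C6 is uncertain; ring B must still be closed and the ring-A alkene and methyl installed. The chosen plan sets against it that C7 is never enolisable until the penultimate step and that C5 and C6 follow from ring geometry.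

Key step: step 17

Remark: locants C1–C15 and face labels (α = face of H1, β = face of the C7 side chain) are those of the target throughout; T is the (2R,5S)-5-(2-acetoxypropan-2-yl)-2-methyloxolan-2-yl group; the C6 and C8 configurations drawn for 11–15 are the expected major epimers and are erased later.

## Route

Step 1
Reactants: 1 (R)-(−)-linalool
Product: 3 cis-linalool oxide (furanoid; 2S,5R), via 6,7-epoxylinalool 2 (not isolated)
Conditions: Shi ketone (D-fructose-derived, 30 mol %), KHSO5 (Oxone), K2CO3, n-Bu4NHSO4, MeCN–CH2(OMe)2–aq. buffer, 0 °C; then CSA (5 mol %), CH2Cl2, 0 °C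
Reagents that add atoms: potassium peroxymonosulfate, [K+].[O-]S(=O)(=O)OO
Why: Shi epoxidation should attack only the trisubstituted alkene and give the (6R)-epoxide 2; acid then triggers 5-exo opening by the tertiary hydroxyl with inversion at C14, setting C11 and C14 cis, and the pyranoid isomer expected as a minor product is removed by chromatography.

Step 2
Reactants: 3 cis-linalool oxide
Product: 4 cis-linalool oxide acetate
Conditions: Ac2O, Et3N, DMAP (0.2 equiv), CH2Cl2, 40 °C
Reagents that add atoms: acetic anhydride, CC(=O)OC(C)=O
Why: DMAP-catalysed acylation of the hindered tertiary alcohol; no stereocentre is touched.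

Step 3
Reactants: 4 cis-linalool oxide acetate
Product: 5 2-[(2S,5R)-5-formyl-5-methyloxolan-2-yl]propan-2-yl acetate
Conditions: O3, CH2Cl2–MeOH, −78 °C; then Me2S, −78 °C → rt
Reagents that add atoms: ozone, [O-][O+]=O
Why: Ozonolysis with reductive work-up cleaves the only alkene to a non-enolisable α-alkoxy aldehyde whose carbonyl carbon is C7.

Step 4
Reactants: 6 (R)-(−)-carvone
Product: 7 (1R,4R,6R)-carvone oxide
Conditions: H2O2 (30 %), NaOH (0.2 equiv), MeOH, 0 °C
Reagents that add atoms: hydrogen peroxide, OO
Why: Weitz–Scheffer epoxidation; hydroperoxide adds trans to the isopropenyl group, so the epoxide lies on the α face, masks C3 as an acceptor and leaves C6 as the only enolisable position.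

Step 5
Reactants: 7 carvone oxide; 5 formyl oxolane acetate
Product: 10 (E)-C6-alkylidene epoxy ketone, via aldol adduct 8 (not isolated), via aldol mesylate 9 (not isolated)
Conditions: LiN(i-Pr)2, THF, −78 °C; then 5; then MsCl, Et3N, −78 → 0 °C; then DBU, 0 °C → rt
Reagents that add atoms: none
Why: Kinetic enolate aldol addition at C6 followed by mesylation and E1cB elimination (aldol condensation); the (E)-alkylidene with T anti to the carbonyl is expected and both aldol stereocentres are erased.

Step 6
Reactants: 10 (E)-C6-alkylidene epoxy ketone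
Product: 11 C7 nitromethyl Michael adduct
Conditions: MeNO2 (solvent), DBU (0.5 equiv), 0 °C → rt
Reagents that add atoms: nitromethane, C[N+](=O)[O-]
Why: Michael addition of nitromethane to the only enone; allylic 1,3-strain between T and C1 forces the isopropenyl group axial on the β face, so the nitronate should add to C7 from the α face and set the C7 configuration of the target.

Step 7
Reactants: 11 C7 nitromethyl Michael adduct
Product: 12 allylic chloride (3-chloroprop-1-en-2-yl at C1)
Conditions: NCS (1.1 equiv), PhSeCl (10 mol %), CH2Cl2, rt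
Reagents that add atoms: N-chlorosuccinimide, O=C1CCC(=O)N1Cl
Why: Selenium-catalysed ene-type allylic chlorination of the electron-rich 1,1-disubstituted alkene; ketone, nitro, epoxide and acetate groups should be untouched.

Step 8
Reactants: 12 allylic chloride
Product: 13 bicyclic nitro epoxy ketone with C10 methylene
Conditions: Pd(PPh3)4 (5 mol %), Cs2CO3 (1.5 equiv), THF, rt
Reagents that add atoms: none
Why: Intramolecular Tsuji–Trost allylation; the nitronate, far more acidic than the ketone, attacks the π-allyl complex of zerovalent palladium (both termini give the same product) and closes C8–C9 in a 6-exo mode with T equatorial.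

Step 9
Reactants: 13 bicyclic nitro epoxy ketone
Product: 15 bicyclic enone (trans-fused), via β-hydroxy ketone 14 (not isolated)
Conditions: Bu3SnH (5 equiv), AIBN (0.3 equiv), PhMe, 110 °C; then DBU, rt
Reagents that add atoms: none
Why: Radical chain reduction replaces the secondary nitro group by hydrogen (radical denitration) and opens the α,β-epoxy ketone to the β-hydroxy ketone, which DBU dehydrates by E1cB to the enone; C1 and C7 are not involved.

Step 10
Reactants: 15 bicyclic enone
Product: 16 6α-hydroxy enone (cis-fused ketol)
Conditions: KN(SiMe3)2 (1.1 equiv), THF, −78 °C; then 2-(phenylsulfonyl)-3-phenyloxaziridine, −78 °C; aq. NH4Cl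
Reagents that add atoms: 2-(phenylsulfonyl)-3-phenyloxaziridine, O=S(=O)(c1ccccc1)N1OC1c1ccccc1
Why: Kinetic α′-enolisation (C4 is sp2 and the acetate is much less acidic toward the silylamide) and enolate hydroxylation with the Davis oxaziridine; the oxidant should approach C6 anti to T, from the α face, giving the cis ring fusion.

Step 11
Reactants: 16 6α-hydroxy enone
Product: 17 3α,4α-epoxy ketol
Conditions: H2O2 (30 %), LiOH (0.3 equiv), MeOH, 0 °C
Reagents that add atoms: hydrogen peroxide, OO
Why: Weitz–Scheffer epoxidation; hydroperoxide should add to C3 on the convex α face because the β face is covered by the axial C1–C10 bond, as in the epoxidation of carvone itself.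

Step 12
Reactants: 17 3α,4α-epoxy ketol
Product: 18 3α,6α-diol with C4=C5
Conditions: N2H4·H2O (3 equiv), AcOH (0.2 equiv), MeOH, 0 °C → rt, under Ar
Reagents that add atoms: none
Why: Wharton transposition; the epoxy hydrazone fragments with loss of N2, moving the alkene to C4=C5 and leaving oxygen on C3, whose configuration is irrelevant because C3 is oxidised later.

Step 13
Reactants: 18 3α,6α-diol with C4=C5
Product: 19 4α,5α-epoxy-3α,6α-diol
Conditions: VO(acac)2 (5 mol %), t-BuOOH (1.5 equiv), CH2Cl2, 0 °C → rt
Reagents that add atoms: tert-butyl hydroperoxide, CC(C)(C)OO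
Why: Hydroxyl-directed vanadium-catalysed epoxidation; both flanking hydroxyls (C3, C6) are on the α face, so oxygen is delivered syn to them and C5–O is set α, cis to C6–O, while the homoallylic exocyclic alkene should react more slowly.

Step 14
Reactants: 19 4α,5α-epoxy-3α,6α-diol
Product: 20 4α,5α-epoxy-6α-hydroxy-3-ketone
Conditions: Dess–Martin periodinane (1.3 equiv), pyridine, CH2Cl2, 0 °C
Reagents that add atoms: none
Why: Dess–Martin oxidation of the secondary C3 carbinol; the tertiary C6 hydroxyl and the epoxide are inert under buffered conditions.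

Step 15
Reactants: 20 4α,5α-epoxy-6α-hydroxy-3-ketone
Product: 21 cis-5α,6α-diol with C3=C4
Conditions: N2H4·H2O (3 equiv), AcOH (0.2 equiv), MeOH, 0 °C → rt, under Ar
Reagents that add atoms: none
Why: Second Wharton transposition; loss of N2 opens the epoxide at C4, returns the alkene to C3=C4 and releases the C5 hydroxyl with its α configuration, so the cis-diol arises without any reagent having to reach the shielded β face.

Step 16
Reactants: 21 cis-5α,6α-diol
Product: 22 cis-diol 5-mesylate
Conditions: (MeSO2)2O (1.2 equiv), Et3N, CH2Cl2, −30 °C; cold aqueous work-up, used crude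
Reagents that add atoms: methanesulfonic anhydride, CS(=O)(=O)OS(C)(=O)=O
Why: Chemoselective sulfonylation of the secondary allylic hydroxyl over the tertiary one; the chloride-free anhydride avoids allylic chloride formation.

Step 17
Reactants: 22 cis-diol 5-mesylate
Product: 23 trans-fused hydroazulen-6-one
Conditions: Et3Al (3 equiv), CH2Cl2, −78 °C; aq. potassium sodium tartrate
Reagents that add atoms: none
Why: Pinacol-type (semipinacol) 1,2-shift; the closest known reaction types are the organoaluminium-promoted rearrangement of 2-sulfonyloxy alcohols and the solvolytic ring contraction of hydronaphthalene diol monosulfonates to hydroazulenones. Et3Al turns the C6 hydroxyl into an aluminium alkoxide and activates the mesylate, and the C6–C1 bond migrates to C5 as C5–O breaks. No ring is closed by an external bond: the ring C1–C6 contracts to ring A by the shift (formally a 3-exo-tet displacement at C5) and the ring C1, C6–C10 expands to ring B as C5 is inserted, with C6 becoming the ketone. C5 is the new stereocentre and is formed with inversion, controlled by the α-mesylate, while C1 migrates with retention, so α-OMs and α-H1 translate into the trans fusion. The step needs migration of C1 rather than C7 and a concerted course rather than allylic ionisation. In the only low-energy conformer of the cis-fused bicycle (T equatorial) the C5–O bond is pseudo-equatorial and antiperiplanar to C6–C1 alone, and it lies in the plane of C3=C4, which disfavours unassisted ionisation. Low temperature and the non-basic medium should protect the β,γ-unsaturated ketone from C5 epimerisation, conjugation and β-elimination of the oxolane oxygen.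

Step 18
Reactants: 23 trans-fused hydroazulen-6-one
Product: 24 target CNP0302132.3
Conditions: NaBH4, MeOH, −20 °C
Reagents that add atoms: none
Why: Borohydride reduction; hydride should add to C6 from the α face, away from T, giving the 6β-alcohol cis to the side chain, and the short cold reaction avoids enolisation toward C5 or C7.

## Compound list

1 | (R)-(−)-linalool, (3R)-3,7-dimethylocta-1,6-dien-3-ol | C=C[C@](C)(O)CCC=C(C)C | starting material
2 | (3R,6R)-6,7-epoxylinalool, (3R)-5-[(2R)-3,3-dimethyloxiran-2-yl]-3-methylpent-1-en-3-ol | C=C[C@](C)(O)CC[C@H]1OC1(C)C | intermediate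
3 | cis-linalool oxide (furanoid), 2-[(2S,5R)-5-ethenyl-5-methyloxolan-2-yl]propan-2-ol | C=C[C@@]1(C)CC[C@@H](C(C)(C)O)O1 | intermediate
4 | 2-[(2S,5R)-5-ethenyl-5-methyloxolan-2-yl]propan-2-yl acetate | C=C[C@@]1(C)CC[C@@H](C(C)(C)OC(C)=O)O1 | intermediate
5 | 2-[(2S,5R)-5-formyl-5-methyloxolan-2-yl]propan-2-yl acetate | O=C[C@@]1(C)CC[C@@H](C(C)(C)OC(C)=O)O1 | intermediate
6 | (R)-(−)-carvone, (5R)-2-methyl-5-(prop-1-en-2-yl)cyclohex-2-en-1-one | CC1=CC[C@@H](C(C)=C)CC1=O | starting material
7 | carvone oxide, (1R,4R,6R)-1-methyl-4-(prop-1-en-2-yl)-7-oxabicyclo[4.1.0]heptan-2-one | C=C(C)[C@@H]1C[C@H]2O[C@@]2(C)C(=O)C1 | intermediate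
8 | aldol adduct: carvone oxide bearing CH(OH)–T at C6 (C6/C7 epimers) | C=C(C)[C@@H]1C[C@H]2O[C@@]2(C)C(=O)C1C(O)[C@@]3(C)CC[C@@H](C(C)(C)OC(C)=O)O3 | intermediate
9 | C7 mesylate of aldol adduct 8 (C6/C7 epimers) | C=C(C)[C@@H]1C[C@H]2O[C@@]2(C)C(=O)C1C(OS(C)(=O)=O)[C@@]3(C)CC[C@@H](C(C)(C)OC(C)=O)O3 | intermediate
10 | carvone oxide with exocyclic (E)-C6=C7H–T (T anti to the C5 carbonyl) | C=C(C)[C@@H]1C[C@H]2O[C@@]2(C)C(=O)/C1=C/[C@@]3(C)CC[C@@H](C(C)(C)OC(C)=O)O3 | intermediate
11 | carvone oxide bearing at C6 the (1S)-2-nitro-1-T-ethyl group (C7 as in the target; 6-H cis to isopropenyl drawn) | C=C(C)[C@@H]1C[C@H]2O[C@@]2(C)C(=O)[C@H]1[C@@H](C[N+](=O)[O-])[C@@]3(C)CC[C@@H](C(C)(C)OC(C)=O)O3 | intermediate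
12 | allylic chloride of 11 (C1 bears 3-chloroprop-1-en-2-yl) | C=C(CCl)[C@@H]1C[C@H]2O[C@@]2(C)C(=O)[C@H]1[C@@H](C[N+](=O)[O-])[C@@]3(C)CC[C@@H](C(C)(C)OC(C)=O)O3 | intermediate
13 | trans-fused bicyclo[4.4.0]decan-5-one: 3α,4α-epoxide, 4-methyl, 7β-T, 8α-nitro, 10-methylidene, 1α-H, 6β-H | C=C1C[C@H]([N+](=O)[O-])[C@@H]([C@@]4(C)CC[C@@H](C(C)(C)OC(C)=O)O4)[C@@H]2C(=O)[C@]3(C)O[C@@H]3C[C@@H]12 | intermediate
14 | trans-fused bicyclo[4.4.0]decan-5-one: 3α-hydroxy, 4-methyl (C4 epimers), 7β-T, 10-methylidene | C=C1CC[C@@H]([C@@]3(C)CC[C@@H](C(C)(C)OC(C)=O)O3)[C@@H]2C(=O)C(C)[C@H](O)C[C@@H]12 | intermediate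
15 | trans-fused bicyclo[4.4.0]dec-3-en-5-one: 4-methyl, 7β-T, 10-methylidene, 1α-H, 6β-H | C=C1CC[C@@H]([C@@]3(C)CC[C@@H](C(C)(C)OC(C)=O)O3)[C@@H]2C(=O)C(C)=CC[C@@H]12 | intermediate
16 | cis-fused 6α-hydroxy bicyclo[4.4.0]dec-3-en-5-one: 4-methyl, 7β-T, 10-methylidene, 1α-H | C=C1CC[C@@H]([C@@]3(C)CC[C@@H](C(C)(C)OC(C)=O)O3)[C@@]2(O)C(=O)C(C)=CC[C@@H]12 | intermediate
17 | cis-fused 3α,4α-epoxy-6α-hydroxy-5-ketone: 4-methyl, 7β-T, 10-methylidene | C=C1CC[C@@H]([C@@]4(C)CC[C@@H](C(C)(C)OC(C)=O)O4)[C@@]2(O)C(=O)[C@]3(C)O[C@@H]3C[C@@H]12 | intermediate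
18 | cis-fused bicyclo[4.4.0]dec-4-ene-3α,6α-diol: 4-methyl, 7β-T, 10-methylidene | C=C1CC[C@@H]([C@@]3(C)CC[C@@H](C(C)(C)OC(C)=O)O3)[C@@]2(O)C=C(C)[C@H](O)C[C@@H]12 | intermediate
19 | cis-fused 4α,5α-epoxy-3α,6α-diol: 4-methyl, 7β-T, 10-methylidene | C=C1CC[C@@H]([C@@]4(C)CC[C@@H](C(C)(C)OC(C)=O)O4)[C@@]2(O)[C@@H]3O[C@]3(C)[C@H](O)C[C@@H]12 | intermediate
20 | cis-fused 4α,5α-epoxy-6α-hydroxy-3-ketone: 4-methyl, 7β-T, 10-methylidene | C=C1CC[C@@H]([C@@]4(C)CC[C@@H](C(C)(C)OC(C)=O)O4)[C@@]2(O)[C@@H]3O[C@]3(C)C(=O)C[C@@H]12 | intermediate
21 | cis-fused bicyclo[4.4.0]dec-3-ene-5α,6α-diol: 4-methyl, 7β-T, 10-methylidene, 1α-H | C=C1CC[C@@H]([C@@]3(C)CC[C@@H](C(C)(C)OC(C)=O)O3)[C@@]2(O)[C@H](O)C(C)=CC[C@@H]12 | intermediate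
22 | 5α-methanesulfonate of diol 21 (6α-OH free) | C=C1CC[C@@H]([C@@]3(C)CC[C@@H](C(C)(C)OC(C)=O)O3)[C@@]2(O)[C@H](OS(C)(=O)=O)C(C)=CC[C@@H]12 | intermediate
23 | trans-fused hydroazul-3-en-6-one: 4-methyl, 7β-T, 10-methylidene, 1α-H, 5β-H | C=C1CC[C@@H]([C@@]3(C)CC[C@@H](C(C)(C)OC(C)=O)O3)C(=O)[C@@H]2C(C)=CC[C@@H]12 | intermediate
24 | target CNP0302132.3: (1R,5S,6S,7R,11R,14S) 6β-hydroxy-4-methyl-10-methylidene-7β-T-hydroazul-3-ene | C=C1CC[C@@H]([C@@]2(C)CC[C@@H](C(C)(C)OC(C)=O)O2)[C@@H](O)[C@@H]2C(C)=CC[C@@H]12 | target

## Step count and least certain steps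

Total: 18 steps. Longest linear sequence: 17 steps (from 1 through steps 1–3 and 5–18); the carvone branch joins at step 5 after one step.

**Step 17 (key step).** The allylic mesylate may ionise to the allyl cation before C1 migrates, which would lose the stereospecificity and open the way to C7 migration or diene formation. The product may also epimerise at C5 or conjugate. The fallback moves the shift to an epoxide and sets out from 16. Luche reduction (NaBH4, CeCl3·7H2O), expected to deliver hydride from the open α face, gives the 5β-alcohol F1. Sulfonylation gives the 5β-mesylate F2, and DBU closes it to the 5α,6α-vinyl epoxide F3 through the anti C6 alkoxide. A Meinwald-type rearrangement with methylaluminium bis(4-bromo-2,6-di-tert-butylphenoxide) at −78 °C then shifts C1 and rejoins the route at 23.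

**Step 6.** Conjugate addition at a β-carbon flanked by the quaternary C11 may be slow, and any (Z)-alkylidene would erode the facial selectivity. The fallback sets out from 10. Allyl cuprate addition (allylMgBr, CuBr·SMe2, Me3SiCl) gives the C7 allyl ketone F4, and allylic chlorination as in step 7 gives F5. Ring-closing metathesis with the second-generation Grubbs catalyst gives the chloromethyl cyclohexene F6. Pd(OAc)2/PBu3 with HCO2NH4 then delivers hydride to the ring terminus of the allyl unit (exocyclic methylene) and hydrogenolyses the epoxy ketone to 14, and DBU returns the route at 15. This path also avoids the nitro group and the tin step.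

**Step 10.** Deprotonation may occur at C2 or at the acetate, or the enolate may add to the sulfonimine by-product. The fallback sets out from 15. α′-Acetoxylation with Mn(OAc)3·2H2O in hot benzene gives the 6α-acetoxy enone F7, and selective methanolysis of this α-acyloxy ketone (K2CO3, MeOH, 0 °C) returns to 16.

**Step 12.** Hydrazone formation at a ketone flanked by two fully substituted carbons may be too slow, leaving time for ketol rearrangement. The fallback sets out from 16 and goes through the 5β-alcohol F1 described above. 1,3-Transposition with catalytic O3ReOSiPh3 moves the hydroxyl to the less hindered C3 and gives F8, and MnO2 oxidises it to the transposed enone F9. Epoxidation with H2O2/LiOH on the α face then returns to the route at 20.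

**Step 18.** Hydride may attack the wrong face and give the 6α-alcohol. The fallback sets out from 23. If the reduction gives the 6α-alcohol F10, Mitsunobu inversion with 4-nitrobenzoic acid gives the 6β-ester F11, and mild methanolysis (K2CO3, MeOH) of this secondary ester beside the tertiary acetate returns to 24.

## Further compounds

F1 | step 17 | cis-fused 5β,6α-diol (5-epimer of 21) | C=C1CC[C@@H]([C@@]3(C)CC[C@@H](C(C)(C)OC(C)=O)O3)[C@@]2(O)[C@@H](O)C(C)=CC[C@@H]12
F2 | step 17 | 5β-methanesulfonate of F1 | C=C1CC[C@@H]([C@@]3(C)CC[C@@H](C(C)(C)OC(C)=O)O3)[C@@]2(O)[C@@H](OS(C)(=O)=O)C(C)=CC[C@@H]12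
F3 | step 17 | 5α,6α-epoxide (vinyl epoxide, C3=C4) | C=C1CC[C@@H]([C@@]4(C)CC[C@@H](C(C)(C)OC(C)=O)O4)[C@]23O[C@@H]3C(C)=CC[C@@H]12
F4 | step 6 | carvone oxide bearing at C6 the 1-T-but-3-enyl group (C7 as in 11) | C=C(C)[C@@H]1C[C@H]2O[C@@]2(C)C(=O)[C@H]1[C@@H](CC=C)[C@@]3(C)CC[C@@H](C(C)(C)OC(C)=O)O3
F5 | step 6 | allylic chloride of F4 | C=C(CCl)[C@@H]1C[C@H]2O[C@@]2(C)C(=O)[C@H]1[C@@H](CC=C)[C@@]3(C)CC[C@@H](C(C)(C)OC(C)=O)O3
F6 | step 6 | ring-closed 10-(chloromethyl) C9=C10 epoxy ketone | ClCC1=CC[C@@H]([C@@]4(C)CC[C@@H](C(C)(C)OC(C)=O)O4)[C@@H]2C(=O)[C@]3(C)O[C@@H]3C[C@@H]12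
F7 | step 10 | 6α-acetoxy enone (acetate of 16) | C=C1CC[C@@H]([C@@]3(C)CC[C@@H](C(C)(C)OC(C)=O)O3)[C@@]2(OC(C)=O)C(=O)C(C)=CC[C@@H]12
F8 | step 12 | 3β,6α-diol with C4=C5 (3-epimer of 18) | C=C1CC[C@@H]([C@@]3(C)CC[C@@H](C(C)(C)OC(C)=O)O3)[C@@]2(O)C=C(C)[C@@H](O)C[C@@H]12
F9 | step 12 | 6α-hydroxy-3-keto C4=C5 enone | C=C1CC[C@@H]([C@@]3(C)CC[C@@H](C(C)(C)OC(C)=O)O3)[C@@]2(O)C=C(C)C(=O)C[C@@H]12
F10 | step 18 | 6α-alcohol (6-epimer of 24) | C=C1CC[C@@H]([C@@]3(C)CC[C@@H](C(C)(C)OC(C)=O)O3)[C@H](O)[C@@H]2C(C)=CC[C@@H]12
F11 | step 18 | 6β-(4-nitrobenzoate) of 24 | C=C1CC[C@@H]([C@@]3(C)CC[C@@H](C(C)(C)OC(C)=O)O3)[C@@H](OC(=O)c3ccc(cc3)[N+](=O)[O-])[C@@H]2C(C)=CC[C@@H]12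
A1 | alternative 1 | ring-B C8 sulfone with C11 tertiary alcohol | C=C1CC(S(=O)(=O)c2ccccc2)[C@@H]([C@](C)(O)CC[C@@H]3OC(C)(C)OC3(C)C)[C@@H](O[Si](C)(C)C(C)(C)C)[C@@H]4C(C)=CC[C@@H]14
A2 | alternative 2 | 6-diazocarvone | C=C(C)[C@@H]1CC=C(C)C(=O)C1=[N+]=[N-]
A3 | alternative 2 | methyl trans-2-methyl-5-isopropenylcyclopent-2-ene-1-carboxylate | C=C(C)[C@@H]1CC=C(C)[C@H]1C(=O)OC
A4 | alternative 3 | trans-2,3-disubstituted cyclopentanone aldol | O=C1CC[C@@H](C(=C)[Si](C)(C)C)[C@@H]1[C@H](O)[C@@H](C=C)[C@@]2(C)CC[C@@H](C(C)(C)OC(C)=O)O2
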